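**Plan**
- Retrosynthesis, in order: C6–CH3 (methyl onto a ring peroxycarbenium ion); ring bond O–C3 (peroxide oxygen onto the alkyl carbon of a β-lactone); the O–O unit at C6 (ozone on a C6=CH2 alkene in methanol); C2–C3 (ketene + aldehyde); C9–C10 (Cu-catalysed alkyl–alkyl coupling); C4–C5 and C7–C8 (double enolate alkylation of a four-carbon dibromide).
- Forward: the chain C3–C16 is built in two directions around C6. The only ring, the 1,2-dioxane, closes in step 10 by 6-exo-tet attack of a C6 hydroperoxy ketal on C3 of the oxetan-2-one that holds C1–C3. This sets C3 by inversion and frees the C1 carboxylic acid in the same event.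
- Feature used: C3 carries the ring oxygen and lies β to the carboxyl carbon C1, so C1–C3 and the carboxyl oxygen can be stored as a strained oxetan-2-one whose C3–O bond is the leaving group. C6, the fully substituted peroxy carbon of the dioxane, is carried at ketal level (OMe as helper) until the ring exists.
- Hidden symmetry: the CH(CH3) carbons C4 and C8 on either side of C6 have the same sense, so one double alkylation gives both as a C2-symmetric diol.
- Stereochemistry: C4 and C8 from the oxazolidinone auxiliary; C12 from (S)-citronellyl bromide; C3 from catalyst-controlled β-lactone formation followed by inversion; C6 from stereoconvergent axial methylation of the peroxycarbenium ion in step 11.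

Key step: step 10

Assumption: in step 8 the alkaloid catalyst is meant as the pseudoenantiomer (quinidine or quinine series) that delivers the 4R lactone; the route relies on the lactone configuration, not on the catalyst name.

**Step 1**
Reactants: 1 (6S)-8-bromo-2,6-dimethyloct-2-ene [(S)-citronellyl bromide]; 2 styrene
Product: 3 [(1E,5S)-7-bromo-5-methylhept-1-en-1-yl]benzene
Conditions: 2 (4 equiv), second-generation Grubbs catalyst RuCl2(=CHPh)(H2IMes)(PCy3) (3 mol %), CH2Cl2, 40 °C
Reagents that add atoms: none
Why: Olefin cross-metathesis of the prenyl-type alkene with styrene should be driven by loss of volatile 2-methylpropene, and the remote stereocentre (later C12) is not touched.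

**Step 2**
Reactants: 3 [(1E,5S)-7-bromo-5-methylhept-1-en-1-yl]benzene
Product: 4 [(5S)-7-bromo-5-methylheptyl]benzene
Conditions: H2 (1 atm), 5% Pd/C, EtOAc, rt
Reagents that add atoms: none
Why: Heterogeneous hydrogenation of the styrenyl double bond under neutral conditions should leave the primary alkyl bromide intact.

**Step 3**
Reactants: 5 (4R)-4-benzyl-3-propanoyl-1,3-oxazolidin-2-one; 6 3-bromo-2-(bromomethyl)prop-1-ene
Product: 7 (4R,4'R)-3,3'-[(2S,6S)-2,6-dimethyl-4-methylideneheptanedioyl]bis(4-benzyl-1,3-oxazolidin-2-one)
Conditions: 5 (2.2 equiv), NaN(SiMe3)2 (2.2 equiv), THF, −78 °C; then 6 (1.0 equiv), −78 → −30 °C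
Reagents that add atoms: none
Why: Evans asymmetric alkylation run in two directions, in which each chelated Z-sodium enolate is alkylated on the face away from the benzyl group by one allylic CH2Br of 6, should set the two CH(CH3) centres (later C4 and C8) with the same sense (2S,6S).

**Step 4**
Reactants: 7 the bis-imide
Product: 8 (2S,6S)-2,6-dimethyl-4-methylideneheptane-1,7-diol
Conditions: LiBH4 (4 equiv), MeOH (4 equiv), THF, 0 °C
Reagents that add atoms: none
Why: Reductive cleavage of both N-acyl oxazolidinones by LiBH4 should give the C2-symmetric diol without touching the stereocentres, and the auxiliary is recovered.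

**Step 5**
Reactants: 8 (2S,6S)-2,6-dimethyl-4-methylideneheptane-1,7-diol
Product: 9 (2S,6S)-7-hydroxy-2,6-dimethyl-4-methylideneheptyl 4-methylbenzenesulfonate
Conditions: TsCl (1.0 equiv), Ag2O (1.5 equiv), KI (0.2 equiv), CH2Cl2, 0 °C → rt
Reagents that add atoms: 4-methylbenzenesulfonyl chloride, Cc1ccc(cc1)S(Cl)(=O)=O
Why: Monosulfonylation of a diol whose two hydroxyl groups are homotopic (C2 axis) can give only one monotosylate, and the Ag2O/KI protocol favours monosubstitution.

**Step 6**
Reactants: 9 the monotosylate; 4 [(5S)-7-bromo-5-methylheptyl]benzene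
Product: 11 (2S,6R,10S)-2,6,10-trimethyl-4-methylidene-14-phenyltetradecan-1-ol, via Grignard reagent 10 (not isolated)
Conditions: 4, Mg, THF, 40 °C (gives 10); separately 9, MeMgCl (1.0 equiv), THF, −40 °C; then 10 (1.5 equiv), Li2CuCl4 (5 mol %), −40 → 0 °C; aq. NH4Cl
Reagents that add atoms: none
Why: Li2CuCl4-catalysed alkyl–alkyl cross-coupling of the primary tosylate with the primary Grignard reagent (the hydroxyl being first turned into its magnesium alkoxide) should join C9 to C10 without involving any stereocentre.

**Step 7**
Reactants: 11 the alcohol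
Product: 12 (2S,6R,10S)-2,6,10-trimethyl-4-methylidene-14-phenyltetradecanal
Conditions: PhI(OAc)2 (1.1 equiv), TEMPO (0.1 equiv), CH2Cl2, rt
Reagents that add atoms: none
Why: The TEMPO/PhI(OAc)2 oxidation should stop at the aldehyde and should neither epimerise the α-stereocentre (C4) nor touch the 1,1-disubstituted alkene.

**Step 8**
Reactants: 12 the aldehyde
Product: 13 (4R)-4-[(2S,6R,10S)-6,10-dimethyl-4-methylidene-14-phenyltetradecan-2-yl]oxetan-2-one
Conditions: AcCl (3 equiv, slow addition), i-Pr2NEt (3 equiv), O-trimethylsilylquinine (15 mol %), LiClO4 (1 equiv), CH2Cl2–Et2O, −78 → −40 °C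
Reagents that add atoms: acetyl chloride, CC(Cl)=O
Why: In this catalytic asymmetric ketene–aldehyde [2+2] cycloaddition (ketene from AcCl and i-Pr2NEt, chiral ammonium enolate, aldol addition to the LiClO4-activated aldehyde, lactonisation) the alkaloid catalyst, not the weak Felkin bias of the α-methyl aldehyde, should fix C3 as the 4R centre of the lactone.

**Step 9**
Reactants: 13 the β-lactone
Product: 14 (4R)-4-[(2S,6R,10S)-4-hydroperoxy-4-methoxy-6,10-dimethyl-14-phenyltetradecan-2-yl]oxetan-2-one (both epimers at the ketal carbon C6)
Conditions: O3, CH2Cl2–MeOH (4:1), −78 °C, Sudan Red 7B as end-point indicator; N2 purge; concentration below 20 °C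
Reagents that add atoms: ozone, [O-][O+]=O; methanol, CO
Why: In this Criegee ozonolysis the electron-rich C6=CH2 alkene should react far faster than the arene, the primary ozonide should fragment to formaldehyde and the more substituted C6 carbonyl oxide, and methanol traps the latter as the α-methoxy hydroperoxide while the neutral β-lactone survives.

**Step 10**
Reactants: 14 the hydroperoxy ketal β-lactone
Product: 15 2-[(3S,4S)-6-[(2R,6S)-2,6-dimethyl-10-phenyldecyl]-6-methoxy-4-methyl-1,2-dioxan-3-yl]acetic acid (both C6 epimers)
Conditions: KOtBu (1.0 equiv), 18-crown-6 (1.1 equiv), THF (0.005 M), −40 → 0 °C; then AcOH (1.0 equiv)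
Reagents that add atoms: none
Why: Proposed new method: KOtBu removes only the hydroperoxy ketal OOH proton, and the crown-separated peroxide anion attacks C3, the alkyl carbon of the β-lactone C–O bond, from the rear, so that the strained four-membered ring opens by alkyl–oxygen cleavage with the C1 carboxylate as leaving group. The closest known reaction types are the SN2 opening of 4-alkyl-oxetan-2-ones at C4 with inversion by azide, thiolate, halide, carboxylate and cuprate nucleophiles, the intramolecular etherification of β-lactones, and the base-mediated 6-exo-tet closure of hydroperoxy ketals onto secondary sulfonates. The 1,2-dioxane closes in the 6-exo-tet mode through a chair in which the C4 methyl is equatorial. C3 is set by stereospecific inversion (4R lactone to 3S), so its configuration is the one fixed in step 8, while C6 stays a ketal mixture on purpose and is set in step 11. The step needs alkyl over acyl attack and no enolisation: acyl attack would require an eight-membered transition state, one equivalent of base leaves the far less acidic lactone α-CH untouched, and high dilution suppresses intermolecular perester or polyester formation. The one event closes the ring, sets C3 and frees the C1 acid without a protecting group.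

**Step 11**
Reactants: 15 the 6-methoxy-1,2-dioxane acid
Product: 16 2-[(3S,4S,6R)-6-[(2R,6S)-2,6-dimethyl-10-phenyldecyl]-4,6-dimethyl-1,2-dioxan-3-yl]acetic acid
Conditions: AlMe3 (4 equiv), CH2Cl2, −78 → −20 °C; aq. potassium sodium tartrate
Reagents that add atoms: trimethylaluminium, C[Al](C)C
Why: Proposed new method: AlMe3 first forms the aluminium carboxylate, then complexes the exocyclic methoxy oxygen (more basic than the peroxide oxygens) and ionises it to the ring peroxycarbenium ion common to both C6 epimers of 15, and methyl is transferred along the axial trajectory of the half-chair with the C4 methyl pseudo-equatorial, anti to that methyl and to the pseudo-axial C3 side chain, which should give 6R; the closest known reaction types are the Lewis-acid-mediated substitution of cyclic peroxyketals by allylsilanes and silyl ketene acetals through peroxycarbenium ions and the AlMe3 C-methylation of cyclic ketals and glycosyl donors through oxocarbenium ions, a reaction type that ring peroxides of 1,2,4-trioxanes tolerate.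

**Compound list**
1 | (6S)-8-bromo-2,6-dimethyloct-2-ene [(S)-citronellyl bromide] | C[C@@H](CCC=C(C)C)CCBr | starting material
2 | styrene | C=Cc1ccccc1 | starting material
3 | [(1E,5S)-7-bromo-5-methylhept-1-en-1-yl]benzene | C[C@@H](CC/C=C/c1ccccc1)CCBr | intermediate
4 | [(5S)-7-bromo-5-methylheptyl]benzene | C[C@@H](CCCCc1ccccc1)CCBr | intermediate
5 | (4R)-4-benzyl-3-propanoyl-1,3-oxazolidin-2-one | CCC(=O)N1[C@H](Cc2ccccc2)COC1=O | starting material
6 | 3-bromo-2-(bromomethyl)prop-1-ene | C=C(CBr)CBr | starting material
7 | (4R,4'R)-3,3'-[(2S,6S)-2,6-dimethyl-4-methylideneheptanedioyl]bis(4-benzyl-1,3-oxazolidin-2-one) | O=C1OC[C@@H](Cc2ccccc2)N1C(=O)[C@@H](C)CC(=C)C[C@H](C)C(=O)N1[C@H](Cc2ccccc2)COC1=O | intermediate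
8 | (2S,6S)-2,6-dimethyl-4-methylideneheptane-1,7-diol | OC[C@@H](C)CC(=C)C[C@H](C)CO | intermediate
9 | (2S,6S)-7-hydroxy-2,6-dimethyl-4-methylideneheptyl 4-methylbenzenesulfonate | Cc1ccc(cc1)S(=O)(=O)OC[C@@H](C)CC(=C)C[C@H](C)CO | intermediate
10 | [(3S)-3-methyl-7-phenylheptyl]magnesium bromide | C[C@@H](CCCCc1ccccc1)CC[Mg]Br | intermediate (not isolated)
11 | (2S,6R,10S)-2,6,10-trimethyl-4-methylidene-14-phenyltetradecan-1-ol | C[C@@H](CCCCc1ccccc1)CCC[C@@H](C)CC(=C)C[C@H](C)CO | intermediate
12 | (2S,6R,10S)-2,6,10-trimethyl-4-methylidene-14-phenyltetradecanal | C[C@@H](CCCCc1ccccc1)CCC[C@@H](C)CC(=C)C[C@H](C)C=O | intermediate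
13 | (4R)-4-[(2S,6R,10S)-6,10-dimethyl-4-methylidene-14-phenyltetradecan-2-yl]oxetan-2-one | C[C@@H](CCCCc1ccccc1)CCC[C@@H](C)CC(=C)C[C@H](C)[C@H]1CC(=O)O1 | intermediate
14 | (4R)-4-[(2S,6R,10S)-4-hydroperoxy-4-methoxy-6,10-dimethyl-14-phenyltetradecan-2-yl]oxetan-2-one (both ketal epimers, centre left undefined) | C[C@@H](CCCCc1ccccc1)CCC[C@@H](C)CC(OC)(OO)C[C@H](C)[C@H]1CC(=O)O1 | intermediate
15 | 2-[(3S,4S)-6-[(2R,6S)-2,6-dimethyl-10-phenyldecyl]-6-methoxy-4-methyl-1,2-dioxan-3-yl]acetic acid (both C6 epimers, centre left undefined) | C[C@@H](CCCCc1ccccc1)CCC[C@@H](C)CC1(OC)C[C@H](C)[C@H](CC(=O)O)OO1 | intermediate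
16 | 2-[(3S,4S,6R)-6-[(2R,6S)-2,6-dimethyl-10-phenyldecyl]-4,6-dimethyl-1,2-dioxan-3-yl]acetic acid | C[C@@H](CCCCc1ccccc1)CCC[C@@H](C)C[C@]1(C)C[C@H](C)[C@H](CC(=O)O)OO1 | target

**Count and risks**
Total steps: 11. Longest linear sequence: 9 (steps 3–11); steps 1–2 make the side-chain bromide that enters in step 6.

Steps most likely to fail:

1. Step 10 (Proposed new method). The peroxide anion may attack the lactone carbonyl (acyl transfer, perester formation), or the lactone may be consumed by oligomerisation, instead of SN2 closure at the hindered secondary C3.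

2. Step 11 (Proposed new method). The organoaluminium may cleave the O–O bond, the ketal may ionise towards the acyclic oxocarbenium ion with ring opening or Hock-type rearrangement, or facial selectivity at C6 may be poor.

3. Step 8. Mismatched double stereodifferentiation (the catalyst must override the Felkin preference of the α-methyl aldehyde) or sluggish addition to the hindered aldehyde may erode the C3 configuration. Fallback with known chemistry, setting out from 12 and returning at 13: aldol addition of doubly deprotonated (R)-2-hydroxy-1,2,2-triphenylethyl acetate (LiN(i-Pr)2, THF; MgBr2; −110 °C) should give (1R)-2-hydroxy-1,2,2-triphenylethyl (3R,4S,8R,12S)-3-hydroxy-4,8,12-trimethyl-6-methylidene-16-phenylhexadecanoate F1 under auxiliary control. KOH, MeOH–H2O gives (3R,4S,8R,12S)-3-hydroxy-4,8,12-trimethyl-6-methylidene-16-phenylhexadecanoic acid F2. Lactonisation by carboxyl activation (PhSO2Cl, pyridine, 0 °C), which retains C3, returns to 13.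

**Further compounds**
F1 | step 8 | (1R)-2-hydroxy-1,2,2-triphenylethyl (3R,4S,8R,12S)-3-hydroxy-4,8,12-trimethyl-6-methylidene-16-phenylhexadecanoate | C[C@@H](CCCCc1ccccc1)CCC[C@@H](C)CC(=C)C[C@H](C)[C@H](O)CC(=O)O[C@H](c1ccccc1)C(O)(c1ccccc1)c1ccccc1
F2 | step 8 | (3R,4S,8R,12S)-3-hydroxy-4,8,12-trimethyl-6-methylidene-16-phenylhexadecanoic acid | C[C@@H](CCCCc1ccccc1)CCC[C@@H](C)CC(=C)C[C@H](C)[C@H](O)CC(=O)O
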